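The plan cuts the C6–C7 bond of the ten-membered carbocycle together with the lactone O–C12 bond. C6 is the one atom bonded both to butenolide carbon C7 and to the lactone ring oxygen, so intramolecular addition of a C7 alkenylchromium dichloride (trivalent chromium) to a C6 aldehyde closes the carbocycle and frees an alkoxide that lactonises onto the cis methyl ester: two rings form in one operation. The substrate is a 2,5-cis tetrahydrofuran (C1–C4 with the oxygen bridge) that carries a CH2CHO arm (C5, C6) on C4 and, on C1, the C10–C9–C8 chain ending in a (Z)-β-iodo-α-(silyloxymethyl)enoate (C7, C11, C12, C13).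

Key step: step 15

Atom numbering used in all names (germacrane type): C1 = CH of the tetrahydrofuran, C2 and C3 = its CH2 groups, C4 = its C(CH3), C5 = the carbon on C4 that ends as the enol-ether CH, C6 = butenolide carbon bearing the ring oxygen, C7=C11 = butenolide alkene, C8 = acyloxy CH, C9 = CH2, C10 = C(CH3)OH, C12 = lactone carbonyl, C13 = CH2O on C11.
Abbreviations: TES = triethylsilyl, TBS = tert-butyldimethylsilyl, Tf = trifluoromethanesulfonyl, 9-BBN = 9-borabicyclo[3.3.1]nonane.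
Remark on C10: a gem-dimethyl carbinol side chain (as in furanoid linalool oxide) cannot supply C10 with CH3, OH and C9 stereoselectively, so the (E)-methyl of (R)-linalool is oxidised before the ring is made and one asymmetric epoxidation then fixes C1 and C10 together.
Assumption: methyl (S)-2-methylglycidate is bought as the single enantiomer; the key step may give either C6 epimer (one is drawn) because C6 becomes sp2 in step 18.

Step 1
Reactants: 1 (R)-linalool
Product: 2 (2E,6R)-2,6-dimethylocta-2,7-diene-1,6-diol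
Conditions: SeO2 (cat.), t-BuOOH, salicylic acid (cat.), CH2Cl2, rt
Reagents that add atoms: tert-butyl hydroperoxide, CC(C)(C)OO; selenium dioxide, O=[Se]=O (oxygen carrier)
Why: Catalytic SeO2 allylic oxidation (ene reaction followed by [2,3]-sigmatropic shift, reoxidised by t-BuOOH) attacks the E-methyl of the trisubstituted alkene selectively, leaving the monosubstituted vinyl group, the tertiary alcohol and the C4 stereocentre untouched.

Step 2
Reactants: 2 (2E,6R)-2,6-dimethylocta-2,7-diene-1,6-diol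
Product: 4 (2R)-2-[(2S,5R)-5-ethenyl-5-methyloxolan-2-yl]propane-1,2-diol, via epoxy diol 3 (not isolated)
Conditions: Ti(OiPr)4 (0.2 equiv), D-(−)-diethyl tartrate (0.25 equiv), t-BuOOH, 4 Å MS, CH2Cl2, −20 °C; then camphorsulfonic acid (cat.), CH2Cl2, 0 °C to rt
Reagents that add atoms: tert-butyl hydroperoxide, CC(C)(C)OO
Why: Sharpless asymmetric epoxidation of the primary allylic alcohol with the D-tartrate gives the (2R,3R)-epoxy alcohol 3 (the tertiary vinyl carbinol is inert), and acid-catalysed 5-exo epoxide opening by the C4 hydroxyl at C1 with inversion, favoured over 6-endo attack because C10 is deactivated by its CH2OH group, sets C1 as S and C10 as R by reagent control and places the two side arms cis on the ring.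

Step 3
Reactants: 4 (2R)-2-[(2S,5R)-5-ethenyl-5-methyloxolan-2-yl]propane-1,2-diol
Product: 6 (2R,5S)-2-ethenyl-2-methyl-5-[(2R)-2-methyloxiran-2-yl]oxolane, via primary tosylate 5 (not isolated)
Conditions: NaH (2.5 equiv), N-tosylimidazole (1.05 equiv), THF, 0 °C to rt
Reagents that add atoms: none
Why: One-pot epoxide formation from a 1,2-diol: the primary alkoxide is sulfonylated selectively and the neighbouring tertiary alkoxide displaces the tosylate (3-exo-tet Williamson closure) without breaking the C10–O bond, so C10 keeps its configuration.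

Step 4
Reactants: 6 (2R,5S)-2-ethenyl-2-methyl-5-[(2R)-2-methyloxiran-2-yl]oxolane
Product: 8 2-[(2R,5S)-2-methyl-5-[(2R)-2-methyloxiran-2-yl]oxolan-2-yl]ethanol, via B-alkyl-9-BBN adduct 7 (not isolated)
Conditions: 9-BBN, THF, 0 °C to rt; then NaOH, H2O2, H2O, 0 °C
Reagents that add atoms: hydrogen peroxide, OO
Why: Hydroboration–oxidation with the bulky 9-BBN is anti-Markovnikov on the monosubstituted alkene and puts oxygen on C6, while 9-BBN leaves the epoxide alone at room temperature.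

Step 5
Reactants: 8 2-[(2R,5S)-2-methyl-5-[(2R)-2-methyloxiran-2-yl]oxolan-2-yl]ethanol
Product: 9 (2R)-2-[(2S,5R)-5-(2-hydroxyethyl)-5-methyloxolan-2-yl]pent-4-en-2-ol
Conditions: CH2=CHMgBr (4 equiv), CuI (0.2 equiv), THF, −40 to 0 °C
Reagents that add atoms: vinylmagnesium bromide, C=C[Mg]Br
Why: CuI-catalysed Grignard opening of the 2,2-disubstituted epoxide is an SN2 attack at the unhindered CH2 (C9), so the C9–C8 bond forms without touching C10, the first equivalent of reagent merely deprotonating the C6 hydroxyl.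

Step 6
Reactants: 9 (2R)-2-[(2S,5R)-5-(2-hydroxyethyl)-5-methyloxolan-2-yl]pent-4-en-2-ol
Product: 10 (2R,5S)-2-methyl-2-[2-(triethylsilyloxy)ethyl]-5-[(2R)-2-(triethylsilyloxy)pent-4-en-2-yl]oxolane
Conditions: TESOTf (2.5 equiv), 2,6-lutidine, CH2Cl2, −78 to 0 °C
Reagents that add atoms: triethylsilyl triflate, CC[Si](CC)(CC)OS(=O)(=O)C(F)(F)F
Why: Silylation with the silyl triflate and 2,6-lutidine is reactive enough to protect the primary C6 and the hindered tertiary C10 hydroxyl in one operation.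

Step 7
Reactants: 10 (2R,5S)-2-methyl-2-[2-(triethylsilyloxy)ethyl]-5-[(2R)-2-(triethylsilyloxy)pent-4-en-2-yl]oxolane
Product: 12 (3R)-3-[(2S,5R)-5-methyl-5-[2-(triethylsilyloxy)ethyl]oxolan-2-yl]-3-(triethylsilyloxy)butanal, via secondary ozonide 11 (not isolated)
Conditions: O3, CH2Cl2, −78 °C; then PPh3, −78 °C to rt
Reagents that add atoms: ozone, [O-][O+]=O
Why: Ozonolysis with reductive work-up cleaves the only alkene to the C8 aldehyde under neutral conditions that silyl ethers tolerate.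

Step 8
Reactants: 12 (3R)-3-[(2S,5R)-5-methyl-5-[2-(triethylsilyloxy)ethyl]oxolan-2-yl]-3-(triethylsilyloxy)butanal; 13 methyl propiolate
Product: 15 methyl (6R)-4-hydroxy-6-[(2S,5R)-5-methyl-5-[2-(triethylsilyloxy)ethyl]oxolan-2-yl]-6-(triethylsilyloxy)hept-2-ynoate (both C8 epimers), via methyl 3-lithiopropiolate 14 (not isolated)
Conditions: 13, LiN(SiMe3)2, THF, −78 °C; then 12, −78 °C; AcOH quench at −78 °C
Reagents that add atoms: none
Why: Addition of the lithium acetylide 14 to the aldehyde at −78 °C forms the C7–C8 bond (carbonyl alkynylation); C8 is left uncontrolled here because it is reset in steps 9 and 10.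

Step 9
Reactants: 15 methyl (6R)-4-hydroxy-6-[(2S,5R)-5-methyl-5-[2-(triethylsilyloxy)ethyl]oxolan-2-yl]-6-(triethylsilyloxy)hept-2-ynoate
Product: 16 methyl (6R)-6-[(2S,5R)-5-methyl-5-[2-(triethylsilyloxy)ethyl]oxolan-2-yl]-4-oxo-6-(triethylsilyloxy)hept-2-ynoate
Conditions: Dess–Martin periodinane, NaHCO3, CH2Cl2, 0 °C to rt
Reagents that add atoms: none
Why: Dess–Martin oxidation converts the propargylic alcohol into the 4-oxo-2-ynoate under buffered, non-basic conditions that avoid β-elimination of the C10 silyloxy group.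

Step 10
Reactants: 16 methyl (6R)-6-[(2S,5R)-5-methyl-5-[2-(triethylsilyloxy)ethyl]oxolan-2-yl]-4-oxo-6-(triethylsilyloxy)hept-2-ynoate
Product: 17 methyl (4S,6R)-4-hydroxy-6-[(2S,5R)-5-methyl-5-[2-(triethylsilyloxy)ethyl]oxolan-2-yl]-6-(triethylsilyloxy)hept-2-ynoate
Conditions: (S)-Alpine-borane [B-isopinocampheyl-9-BBN from (−)-α-pinene] (2 equiv), THF (concentrated), rt; then CH3CHO; then MeOH, volatiles removed in vacuo
Reagents that add atoms: none
Why: Midland reduction: the chiral trialkylborane transfers its β-hydride to the activated ynone through a boat-like six-membered transition state with the slim alkynyl group beside the pinanyl methyl, so the (S)-reagent gives the (8S) propargylic alcohol by reagent control, the sense being that established for alkynyl ketones.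

Step 11
Reactants: 17 methyl (4S,6R)-4-hydroxy-6-[(2S,5R)-5-methyl-5-[2-(triethylsilyloxy)ethyl]oxolan-2-yl]-6-(triethylsilyloxy)hept-2-ynoate
Product: 18 methyl (4S,6R)-4-(tert-butyldimethylsilyloxy)-6-[(2S,5R)-5-methyl-5-[2-(triethylsilyloxy)ethyl]oxolan-2-yl]-6-(triethylsilyloxy)hept-2-ynoate
Conditions: TBSOTf, 2,6-lutidine, CH2Cl2, −78 °C
Reagents that add atoms: tert-butyldimethylsilyl triflate, CC(C)(C)[Si](C)(C)OS(=O)(=O)C(F)(F)F
Why: Silyl ether formation with the triflate protects the hindered propargylic hydroxyl so that it cannot lactonise or chelate in the next steps.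

Step 12
Reactants: 18 methyl (4S,6R)-4-(tert-butyldimethylsilyloxy)-6-[(2S,5R)-5-methyl-5-[2-(triethylsilyloxy)ethyl]oxolan-2-yl]-6-(triethylsilyloxy)hept-2-ynoate; 19 formaldehyde
Product: 21 methyl (2Z,4S,6R)-4-(tert-butyldimethylsilyloxy)-2-(hydroxymethyl)-3-iodo-6-[(2S,5R)-5-methyl-5-[2-(triethylsilyloxy)ethyl]oxolan-2-yl]-6-(triethylsilyloxy)hept-2-enoate, via iodomagnesium β-iodoallenolate 20 (not isolated)
Conditions: MgI2 (1.5 equiv), monomeric HCHO (from cracked paraformaldehyde, excess), CH2Cl2, −78 to −20 °C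
Reagents that add atoms: magnesium iodide, [Mg+2].[I-].[I-]
Why: MgI2-promoted iodo-aldol (halo-aldol) reaction: conjugate addition of iodide to the MgI2-activated ynoate gives β-iodoallenolate 20, which is hydroxymethylated at C11 by the small electrophile formaldehyde from the side away from iodine under kinetic low-temperature control, so iodine should end cis to the ester (Z) while C8 is untouched.

Step 13
Reactants: 21 methyl (2Z,4S,6R)-4-(tert-butyldimethylsilyloxy)-2-(hydroxymethyl)-3-iodo-6-[(2S,5R)-5-methyl-5-[2-(triethylsilyloxy)ethyl]oxolan-2-yl]-6-(triethylsilyloxy)hept-2-enoate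
Product: 22 methyl (2Z,4S,6R)-4-(tert-butyldimethylsilyloxy)-2-[(tert-butyldimethylsilyloxy)methyl]-3-iodo-6-[(2S,5R)-5-methyl-5-[2-(triethylsilyloxy)ethyl]oxolan-2-yl]-6-(triethylsilyloxy)hept-2-enoate
Conditions: TBSCl, imidazole, DMF, 0 °C to rt
Reagents that add atoms: tert-butyldimethylsilyl chloride, CC(C)(C)[Si](C)(C)Cl
Why: Standard silylation of the primary allylic alcohol gives the second TBS ether and leaves the vinyl iodide and the ester untouched.

Step 14
Reactants: 22 methyl (2Z,4S,6R)-4-(tert-butyldimethylsilyloxy)-2-[(tert-butyldimethylsilyloxy)methyl]-3-iodo-6-[(2S,5R)-5-methyl-5-[2-(triethylsilyloxy)ethyl]oxolan-2-yl]-6-(triethylsilyloxy)hept-2-enoate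
Product: 23 methyl (2Z,4S,6R)-4-(tert-butyldimethylsilyloxy)-2-[(tert-butyldimethylsilyloxy)methyl]-3-iodo-6-[(2S,5R)-5-methyl-5-(2-oxoethyl)oxolan-2-yl]-6-(triethylsilyloxy)hept-2-enoate
Conditions: (COCl)2, DMSO, CH2Cl2, −78 to −40 °C; then Et3N, −78 to 0 °C
Reagents that add atoms: none
Why: Swern oxidation of a silyl ether: activated DMSO converts the primary triethylsilyl ether directly into the aldehyde, whereas the tertiary triethylsilyl ether has no carbinol hydrogen and the bulkier TBS ethers do not react, so C6 is unmasked and oxidised in one operation.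

Step 15
Reactants: 23 methyl (2Z,4S,6R)-4-(tert-butyldimethylsilyloxy)-2-[(tert-butyldimethylsilyloxy)methyl]-3-iodo-6-[(2S,5R)-5-methyl-5-(2-oxoethyl)oxolan-2-yl]-6-(triethylsilyloxy)hept-2-enoate
Product: 26 (1S,4R,8S,10R)-8,13-bis(tert-butyldimethylsilyloxy)-1,4-epoxy-10-(triethylsilyloxy)germacr-7(11)-en-6,12-olide (tricyclic γ-H butenolide; 6S epimer drawn), via alkenyl-CrCl2 species 24 (not isolated), via CrCl2-bound alkoxide 25 (not isolated)
Conditions: CrCl2 (10 equiv), NiCl2 (0.2 equiv), DMSO/THF (3:1), rt, syringe-pump addition of 23 to a final 0.002 M; aqueous ethylenediamine work-up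
Reagents that add atoms: none
Why: CrCl2 reduces NiCl2 to zerovalent nickel, which inserts into the C7–I bond with retention of alkene geometry and hands the alkenyl group to chromium, and the resulting alkenylchromium dichloride 24 (trivalent chromium) adds to the C6 aldehyde (Nozaki–Hiyama–Kishi reaction). The closest known reaction types are Ni/Cr-mediated macrocyclisations of iodoalkene aldehydes across oxygen-bridged medium rings and couplings of (Z)-β-iodoenoates with aldehydes that lactonise in the flask. The ten-membered carbocycle closes by 10-exo-trig addition to the aldehyde carbonyl, and the butenolide by 5-exo-trig acyl substitution of the CrCl2-bound C6 alkoxide 25 on the cis methyl ester with loss of methoxide. The new C6 stereocentre is governed by the substrate (the conformation imposed by the 2,5-cis tetrahydrofuran and the C8 silyloxy group in the cyclisation transition state) and needs no control, because C6 becomes sp2 in step 18. What the step does need is chemoselectivity for the C–I bond and the aldehyde, which the mild, weakly basic organochromium provides in the presence of three silyl ethers, the ester and the allylic C8 oxygen, and a Z iodoenoate so that the ester sits next to the new alkoxide, which is built in at step 12 and kept by the stereoretentive metalation; high dilution with slow addition suppresses intermolecular coupling.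

Step 16
Reactants: 26 (1S,4R,8S,10R)-8,13-bis(tert-butyldimethylsilyloxy)-1,4-epoxy-10-(triethylsilyloxy)germacr-7(11)-en-6,12-olide
Product: 27 (1S,4R,8S,10R)-8,12,13-tris(tert-butyldimethylsilyloxy)-1,4:6,12-diepoxy-10-(triethylsilyloxy)germacra-6,11-diene (fused 2-silyloxyfuran)
Conditions: TBSOTf, Et3N, CH2Cl2, 0 °C
Reagents that add atoms: tert-butyldimethylsilyl triflate, CC(C)(C)[Si](C)(C)OS(=O)(=O)C(F)(F)F
Why: Soft enolisation (Et3N with the silyl triflate) removes the acidic C6 hydrogen of the butenolide and traps the dienolate on oxygen as the aromatic 2-silyloxyfuran, which erases the C6 stereocentre.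

Step 17
Reactants: 27 fused 2-silyloxyfuran
Product: 28 (1S,4R,8S,10R)-8,13-bis(tert-butyldimethylsilyloxy)-1,4-epoxy-6-hydroxy-10-(triethylsilyloxy)germacr-7(11)-en-6,12-olide (γ-hydroxybutenolide, C6 anomers)
Conditions: dimethyldioxirane, acetone/CH2Cl2, −78 °C; then pH 7 aqueous work-up
Reagents that add atoms: dimethyldioxirane, CC1(C)OO1
Why: Dimethyldioxirane epoxidises the electron-rich C6=C7 bond of the 2-silyloxyfuran and the epoxide collapses with loss of the silyl group to the γ-hydroxybutenolide (silyloxyfuran oxidation), placing oxygen on C6 as a mixture of anomers that converge in step 18.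

Step 18
Reactants: 28 γ-hydroxybutenolide
Product: 30 (1S,4R,5E,8S,10R)-8,13-bis(tert-butyldimethylsilyloxy)-1,4-epoxy-10-(triethylsilyloxy)germacra-5,7(11)-dien-6,12-olide, via hemiketal mesylate 29 (not isolated)
Conditions: MsCl, Et3N, CH2Cl2, −20 to 0 °C
Reagents that add atoms: none
Why: Dehydration of the γ-hydroxybutenolide by sulfonylation and E1-type elimination through the acyloxocarbenium ion can only remove a C5 hydrogen, and the medium-ring constraint allows only the alkene with C4 cis to C7 (5E), as in the target.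

Step 19
Reactants: 30 tris-silylated (5E)-ylidenebutenolide
Product: 31 (1S,4R,5E,8S,10R)-1,4-epoxy-8,10,13-trihydroxygermacra-5,7(11)-dien-6,12-olide
Conditions: HF·pyridine, pyridine, THF, 0 °C to rt
Reagents that add atoms: none
Why: Fluoride cleaves the three silyl ethers (global desilylation) under buffered, weakly acidic conditions that the dienyl lactone and the tertiary alcohol tolerate.

Step 20
Reactants: 31 (1S,4R,5E,8S,10R)-1,4-epoxy-8,10,13-trihydroxygermacra-5,7(11)-dien-6,12-olide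
Product: 32 (1S,4R,5E,8S,10R)-13-acetoxy-1,4-epoxy-8,10-dihydroxygermacra-5,7(11)-dien-6,12-olide
Conditions: AcCl (1.1 equiv), 2,4,6-collidine, CH2Cl2, −78 °C
Reagents that add atoms: acetyl chloride, CC(=O)Cl
Why: Acetyl chloride with the hindered base collidine at low temperature acylates the primary C13 hydroxyl selectively over the secondary C8 and tertiary C10 hydroxyls.

Step 21
Reactants: 33 methyl (S)-2-methylglycidate
Product: 34 potassium (S)-2-methyloxirane-2-carboxylate
Conditions: KOH (1.0 equiv), EtOH, 0 °C to rt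
Reagents that add atoms: potassium hydroxide, [K+].[OH-]
Why: Saponification with one equivalent of KOH gives the stable potassium glycidate, whose quaternary stereocentre has no α-hydrogen and cannot epimerise.

Step 22
Reactants: 32 (1S,4R,5E,8S,10R)-13-acetoxy-1,4-epoxy-8,10-dihydroxygermacra-5,7(11)-dien-6,12-olide; 34 potassium (S)-2-methyloxirane-2-carboxylate
Product: 36 (1S,4R,5E,8S,10R)-13-acetoxy-1,4-epoxy-10-hydroxy-8-{[(2S)-2-methyloxiran-2-yl]carbonyloxy}germacra-5,7(11)-dien-6,12-olide (CNP0142137.1), via mixed anhydride 35 (not isolated)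
Conditions: 34, 2,4,6-trichlorobenzoyl chloride, THF, rt; then 32, DMAP, Et3N, toluene, rt
Reagents that add atoms: none
Why: Yamaguchi esterification: the mixed anhydride 35 transfers the glycidoyl group under DMAP catalysis to the secondary C8 hydroxyl, the tertiary C10 hydroxyl being too hindered to react, and no stereocentre of either partner is involved.

Compound list
1 | (R)-linalool, (3R)-3,7-dimethylocta-1,6-dien-3-ol | C=C[C@@](O)(C)CCC=C(C)C | starting material
2 | (2E,6R)-2,6-dimethylocta-2,7-diene-1,6-diol | C=C[C@@](O)(C)CC/C=C(\C)CO | intermediate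
3 | [(2R,3R)-3-[(3R)-3-hydroxy-3-methylpent-4-enyl]-2-methyloxiran-2-yl]methanol (not isolated) | C=C[C@@](O)(C)CC[C@H]1O[C@]1(C)CO | intermediate
4 | (2R)-2-[(2S,5R)-5-ethenyl-5-methyloxolan-2-yl]propane-1,2-diol | C=C[C@@]1(C)CC[C@H](O1)[C@](C)(O)CO | intermediate
5 | (2R)-2-[(2S,5R)-5-ethenyl-5-methyloxolan-2-yl]-2-hydroxypropyl 4-methylbenzenesulfonate (not isolated) | C=C[C@@]1(C)CC[C@H](O1)[C@](C)(O)COS(=O)(=O)c1ccc(C)cc1 | intermediate
6 | (2R,5S)-2-ethenyl-2-methyl-5-[(2R)-2-methyloxiran-2-yl]oxolane | C=C[C@@]1(C)CC[C@H](O1)[C@@]2(C)CO2 | intermediate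
7 | 9-[2-[(2S,5S)-2-methyl-5-[(2R)-2-methyloxiran-2-yl]oxolan-2-yl]ethyl]-9-borabicyclo[3.3.1]nonane (not isolated) | C1CCC2CCCC1B2CC[C@@]3(C)CC[C@H](O3)[C@@]4(C)CO4 | intermediate
8 | 2-[(2R,5S)-2-methyl-5-[(2R)-2-methyloxiran-2-yl]oxolan-2-yl]ethanol | OCC[C@@]1(C)CC[C@H](O1)[C@@]2(C)CO2 | intermediate
9 | (2R)-2-[(2S,5R)-5-(2-hydroxyethyl)-5-methyloxolan-2-yl]pent-4-en-2-ol | OCC[C@@]1(C)CC[C@H](O1)[C@](C)(O)CC=C | intermediate
10 | (2R,5S)-2-methyl-2-[2-(triethylsilyloxy)ethyl]-5-[(2R)-2-(triethylsilyloxy)pent-4-en-2-yl]oxolane | CC[Si](CC)(CC)OCC[C@@]1(C)CC[C@H](O1)[C@](C)(O[Si](CC)(CC)CC)CC=C | intermediate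
11 | secondary ozonide of 10 (1,2,4-trioxolan-3-yl in place of the vinyl group; not isolated) | CC[Si](CC)(CC)OCC[C@@]1(C)CC[C@H](O1)[C@](C)(O[Si](CC)(CC)CC)CC2OCOO2 | intermediate
12 | (3R)-3-[(2S,5R)-5-methyl-5-[2-(triethylsilyloxy)ethyl]oxolan-2-yl]-3-(triethylsilyloxy)butanal | CC[Si](CC)(CC)OCC[C@@]1(C)CC[C@H](O1)[C@](C)(O[Si](CC)(CC)CC)CC=O | intermediate
13 | methyl propiolate | C#CC(=O)OC | starting material
14 | methyl 3-lithiopropiolate (not isolated) | [Li]C#CC(=O)OC | intermediate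
15 | methyl (6R)-4-hydroxy-6-[(2S,5R)-5-methyl-5-[2-(triethylsilyloxy)ethyl]oxolan-2-yl]-6-(triethylsilyloxy)hept-2-ynoate (C8 epimers) | CC[Si](CC)(CC)OCC[C@@]1(C)CC[C@H](O1)[C@](C)(O[Si](CC)(CC)CC)CC(O)C#CC(=O)OC | intermediate
16 | methyl (6R)-6-[(2S,5R)-5-methyl-5-[2-(triethylsilyloxy)ethyl]oxolan-2-yl]-4-oxo-6-(triethylsilyloxy)hept-2-ynoate | CC[Si](CC)(CC)OCC[C@@]1(C)CC[C@H](O1)[C@](C)(O[Si](CC)(CC)CC)CC(=O)C#CC(=O)OC | intermediate
17 | methyl (4S,6R)-4-hydroxy-6-[(2S,5R)-5-methyl-5-[2-(triethylsilyloxy)ethyl]oxolan-2-yl]-6-(triethylsilyloxy)hept-2-ynoate | CC[Si](CC)(CC)OCC[C@@]1(C)CC[C@H](O1)[C@](C)(O[Si](CC)(CC)CC)C[C@H](O)C#CC(=O)OC | intermediate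
18 | methyl (4S,6R)-4-(tert-butyldimethylsilyloxy)-6-[(2S,5R)-5-methyl-5-[2-(triethylsilyloxy)ethyl]oxolan-2-yl]-6-(triethylsilyloxy)hept-2-ynoate | CC[Si](CC)(CC)OCC[C@@]1(C)CC[C@H](O1)[C@](C)(O[Si](CC)(CC)CC)C[C@H](O[Si](C)(C)C(C)(C)C)C#CC(=O)OC | intermediate
19 | formaldehyde | C=O | starting material
20 | iodomagnesium β-iodoallenolate of 18 (iodide added at C7; not isolated) | CC[Si](CC)(CC)OCC[C@@]1(C)CC[C@H](O1)[C@](C)(O[Si](CC)(CC)CC)C[C@H](O[Si](C)(C)C(C)(C)C)C(I)=C=C(OC)O[Mg]I | intermediate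
21 | methyl (2Z,4S,6R)-4-(tert-butyldimethylsilyloxy)-2-(hydroxymethyl)-3-iodo-6-[(2S,5R)-5-methyl-5-[2-(triethylsilyloxy)ethyl]oxolan-2-yl]-6-(triethylsilyloxy)hept-2-enoate | CC[Si](CC)(CC)OCC[C@@]1(C)CC[C@H](O1)[C@](C)(O[Si](CC)(CC)CC)C[C@H](O[Si](C)(C)C(C)(C)C)/C(I)=C(\CO)C(=O)OC | intermediate
22 | methyl (2Z,4S,6R)-4-(tert-butyldimethylsilyloxy)-2-[(tert-butyldimethylsilyloxy)methyl]-3-iodo-6-[(2S,5R)-5-methyl-5-[2-(triethylsilyloxy)ethyl]oxolan-2-yl]-6-(triethylsilyloxy)hept-2-enoate | CC[Si](CC)(CC)OCC[C@@]1(C)CC[C@H](O1)[C@](C)(O[Si](CC)(CC)CC)C[C@H](O[Si](C)(C)C(C)(C)C)/C(I)=C(\CO[Si](C)(C)C(C)(C)C)C(=O)OC | intermediate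
23 | methyl (2Z,4S,6R)-4-(tert-butyldimethylsilyloxy)-2-[(tert-butyldimethylsilyloxy)methyl]-3-iodo-6-[(2S,5R)-5-methyl-5-(2-oxoethyl)oxolan-2-yl]-6-(triethylsilyloxy)hept-2-enoate (key-step substrate) | O=CC[C@@]1(C)CC[C@H](O1)[C@](C)(O[Si](CC)(CC)CC)C[C@H](O[Si](C)(C)C(C)(C)C)/C(I)=C(\CO[Si](C)(C)C(C)(C)C)C(=O)OC | intermediate
24 | alkenylchromium dichloride from 23 (CrCl2 on C7 in place of iodine, geometry retained; not isolated) | O=CC[C@@]1(C)CC[C@H](O1)[C@](C)(O[Si](CC)(CC)CC)C[C@H](O[Si](C)(C)C(C)(C)C)/C([Cr](Cl)Cl)=C(\CO[Si](C)(C)C(C)(C)C)C(=O)OC | intermediate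
25 | CrCl2-bound C6 alkoxide of the ten-membered methyl 6-hydroxy-germacr-7(11)-en-12-oate (ester cis to C6; 6S drawn; not isolated) | COC(=O)/C(CO[Si](C)(C)C(C)(C)C)=C1\[C@@H](O[Cr](Cl)Cl)C[C@@]2(C)CC[C@H](O2)[C@](C)(O[Si](CC)(CC)CC)C[C@@H]1O[Si](C)(C)C(C)(C)C | intermediate
26 | (1S,4R,8S,10R)-8,13-bis(tert-butyldimethylsilyloxy)-1,4-epoxy-10-(triethylsilyloxy)germacr-7(11)-en-6,12-olide (6S drawn, either C6 epimer serves; key-step product) | CC(C)(C)[Si](C)(C)OCC1=C2[C@H](C[C@@]3(C)CC[C@H](O3)[C@](C)(O[Si](CC)(CC)CC)C[C@@H]2O[Si](C)(C)C(C)(C)C)OC1=O | intermediate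
27 | (1S,4R,8S,10R)-8,12,13-tris(tert-butyldimethylsilyloxy)-1,4:6,12-diepoxy-10-(triethylsilyloxy)germacra-6,11-diene (fused 2-silyloxyfuran) | CC(C)(C)[Si](C)(C)OCc1c2c(C[C@@]3(C)CC[C@H](O3)[C@](C)(O[Si](CC)(CC)CC)C[C@@H]2O[Si](C)(C)C(C)(C)C)oc1O[Si](C)(C)C(C)(C)C | intermediate
28 | (1S,4R,8S,10R)-8,13-bis(tert-butyldimethylsilyloxy)-1,4-epoxy-6-hydroxy-10-(triethylsilyloxy)germacr-7(11)-en-6,12-olide (C6 anomers) | CC(C)(C)[Si](C)(C)OCC1=C2C(O)(C[C@@]3(C)CC[C@H](O3)[C@](C)(O[Si](CC)(CC)CC)C[C@@H]2O[Si](C)(C)C(C)(C)C)OC1=O | intermediate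
29 | C6 methanesulfonate of 28 (not isolated) | CC(C)(C)[Si](C)(C)OCC1=C2C(OS(C)(=O)=O)(C[C@@]3(C)CC[C@H](O3)[C@](C)(O[Si](CC)(CC)CC)C[C@@H]2O[Si](C)(C)C(C)(C)C)OC1=O | intermediate
30 | (1S,4R,5E,8S,10R)-8,13-bis(tert-butyldimethylsilyloxy)-1,4-epoxy-10-(triethylsilyloxy)germacra-5,7(11)-dien-6,12-olide | CC(C)(C)[Si](C)(C)OCC1=C2/C(=C\[C@@]3(C)CC[C@H](O3)[C@](C)(O[Si](CC)(CC)CC)C[C@@H]2O[Si](C)(C)C(C)(C)C)OC1=O | intermediate
31 | (1S,4R,5E,8S,10R)-1,4-epoxy-8,10,13-trihydroxygermacra-5,7(11)-dien-6,12-olide | OCC1=C2/C(=C\[C@@]3(C)CC[C@H](O3)[C@](C)(O)C[C@@H]2O)OC1=O | intermediate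
32 | (1S,4R,5E,8S,10R)-13-acetoxy-1,4-epoxy-8,10-dihydroxygermacra-5,7(11)-dien-6,12-olide | CC(=O)OCC1=C2/C(=C\[C@@]3(C)CC[C@H](O3)[C@](C)(O)C[C@@H]2O)OC1=O | intermediate
33 | methyl (S)-2-methylglycidate, methyl (2S)-2-methyloxirane-2-carboxylate | COC(=O)[C@]1(C)CO1 | starting material
34 | potassium (2S)-2-methyloxirane-2-carboxylate | [K+].[O-]C(=O)[C@]1(C)CO1 | intermediate
35 | (2S)-2-methyloxirane-2-carboxylic 2,4,6-trichlorobenzoic anhydride (not isolated) | O=C(OC(=O)[C@]1(C)CO1)c1c(Cl)cc(Cl)cc1Cl | intermediate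
36 | (1S,4R,5E,8S,10R)-13-acetoxy-1,4-epoxy-10-hydroxy-8-{[(2S)-2-methyloxiran-2-yl]carbonyloxy}germacra-5,7(11)-dien-6,12-olide (CNP0142137.1) | CC(=O)OCC1=C2/C(=C\[C@@]3(C)CC[C@H](O3)[C@](C)(O)C[C@@H]2OC(=O)[C@]2(C)CO2)OC1=O | target

Total step count: 22. Longest linear sequence: 21 steps (steps 1–20 and 22 from (R)-linalool); step 21 is a one-step side branch.

Steps most likely to fail

1. Step 15 (key step). Closure of the strained ten-membered ring may be outrun by intermolecular coupling, or the alkenylchromium may be protonated before it reaches the aldehyde, which returns the de-iodinated enoate. The fallback closes the same C6–C7 bond at the ketone oxidation level by intramolecular acylation instead of carbonyl addition. It sets out from aldehyde 23. Pinnick oxidation (NaClO2, NaH2PO4, 2-methyl-2-butene) gives the C6 carboxylic acid F1. Amide coupling with MeNHOMe·HCl (EDC, i-Pr2NEt) gives the Weinreb amide F2. Iodine–magnesium exchange with i-PrMgCl·LiCl in dilute THF at −78 °C, then warming to −20 °C, lets the ester-chelated alkenyl–MgCl acylate itself on the amide and should give the ten-membered (Z)-γ-keto enoate F3. Ester hydrolysis with Me3SnOH (1,2-dichloroethane, 70 °C) gives the keto acid, which closes to its ring tautomer, hydroxybutenolide 28. The route is rejoined at 28, and steps 16 and 17 are not needed.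

2. Step 12. Alkene geometry may be lost if formaldehyde attacks the allenolate from the iodine side or if reversible iodide addition equilibrates the product; the Lewis acid may also strip the primary TES ether. The fallback builds the tetrasubstituted alkene by a chelation-controlled anti-carbometalation, where the geometry is fixed by a five-membered magnesium chelate. It sets out from ynoate 18. Reduction with (i-Bu)2AlH (CH2Cl2, −78 °C) gives the propargylic alcohol F4 (C12 as CH2OH). Alkoxide-directed anti-carbomagnesiation with CH2=CHMgCl (THF/toluene, 70 °C) places vinyl on C11 and magnesium on C7 cis to the CH2O group, and quenching with I2 gives the (Z)-iodo dienol F5. MnO2 gives the enal F6, NaClO2 (NaH2PO4, 2-methyl-2-butene) the acid F7, and TMSCHN2 the methyl dienoate F8. Ozonolysis of the electron-richer terminal vinyl group (O3, CH2Cl2/MeOH, −78 °C) with NaBH4 work-up turns it into the C13 CH2OH group, and the route is rejoined at 21.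

3. Step 22. Acylation of the hindered secondary C8 hydroxyl may be slow enough for DMAP or carboxylate to displace the activated allylic C13 acetate, or for the acetyl group to migrate from O13 to O8. The fallback inverts the order of the two acylations so that no allylic acetate is present during the slow esterification. It sets out from triol 31. TBSCl and imidazole silylate the primary hydroxyl selectively and give the 13-silyl ether F9. Acylation of the C8 hydroxyl with mixed anhydride 35 (DMAP, toluene) gives the 8-glycidate F10. HF·pyridine buffered with pyridine removes the primary silyl group and gives the 13-alcohol F11. Acetylation (AcCl, 2,4,6-collidine, −78 °C) then gives 36.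

Further compounds
F1 | step 15 | C6 carboxylic acid from 23: (2Z,4S,6R) iodoenoate with a carboxymethyl group on the oxolane | OC(=O)C[C@@]1(C)CC[C@H](O1)[C@](C)(O[Si](CC)(CC)CC)C[C@H](O[Si](C)(C)C(C)(C)C)/C(I)=C(\CO[Si](C)(C)C(C)(C)C)C(=O)OC
F2 | step 15 | N-methoxy-N-methylamide (Weinreb amide) of F1 | CON(C)C(=O)C[C@@]1(C)CC[C@H](O1)[C@](C)(O[Si](CC)(CC)CC)C[C@H](O[Si](C)(C)C(C)(C)C)/C(I)=C(\CO[Si](C)(C)C(C)(C)C)C(=O)OC
F3 | step 15 | methyl (1S,4R,8S,10R)-8,13-bis(tert-butyldimethylsilyloxy)-1,4-epoxy-6-oxo-10-(triethylsilyloxy)germacr-7(11)-en-12-oate (ester cis to C6) | COC(=O)/C(CO[Si](C)(C)C(C)(C)C)=C1\C(=O)C[C@@]2(C)CC[C@H](O2)[C@](C)(O[Si](CC)(CC)CC)C[C@@H]1O[Si](C)(C)C(C)(C)C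
F4 | step 12 | (4S,6R)-4-(tert-butyldimethylsilyloxy)-6-[(2S,5R)-5-methyl-5-[2-(triethylsilyloxy)ethyl]oxolan-2-yl]-6-(triethylsilyloxy)hept-2-yn-1-ol | CC[Si](CC)(CC)OCC[C@@]1(C)CC[C@H](O1)[C@](C)(O[Si](CC)(CC)CC)C[C@H](O[Si](C)(C)C(C)(C)C)C#CCO
F5 | step 12 | (2Z,4S,6R)-2-ethenyl-3-iodo hept-2-en-1-ol analogue of F4 (iodine cis to CH2OH) | CC[Si](CC)(CC)OCC[C@@]1(C)CC[C@H](O1)[C@](C)(O[Si](CC)(CC)CC)C[C@H](O[Si](C)(C)C(C)(C)C)/C(I)=C(\C=C)CO
F6 | step 12 | (2Z)-2-ethenyl-3-iodo enal from F5 | CC[Si](CC)(CC)OCC[C@@]1(C)CC[C@H](O1)[C@](C)(O[Si](CC)(CC)CC)C[C@H](O[Si](C)(C)C(C)(C)C)/C(I)=C(\C=C)C=O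
F7 | step 12 | (2Z)-2-ethenyl-3-iodo enoic acid from F6 | CC[Si](CC)(CC)OCC[C@@]1(C)CC[C@H](O1)[C@](C)(O[Si](CC)(CC)CC)C[C@H](O[Si](C)(C)C(C)(C)C)/C(I)=C(\C=C)C(=O)O
F8 | step 12 | methyl (2Z)-2-ethenyl-3-iodo enoate from F7 | CC[Si](CC)(CC)OCC[C@@]1(C)CC[C@H](O1)[C@](C)(O[Si](CC)(CC)CC)C[C@H](O[Si](C)(C)C(C)(C)C)/C(I)=C(\C=C)C(=O)OC
F9 | step 22 | (1S,4R,5E,8S,10R)-13-(tert-butyldimethylsilyloxy)-1,4-epoxy-8,10-dihydroxygermacra-5,7(11)-dien-6,12-olide | CC(C)(C)[Si](C)(C)OCC1=C2/C(=C\[C@@]3(C)CC[C@H](O3)[C@](C)(O)C[C@@H]2O)OC1=O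
F10 | step 22 | 8-[(2S)-2-methyloxirane-2-carbonyl] ester of F9 | CC(C)(C)[Si](C)(C)OCC1=C2/C(=C\[C@@]3(C)CC[C@H](O3)[C@](C)(O)C[C@@H]2OC(=O)[C@]2(C)CO2)OC1=O
F11 | step 22 | (1S,4R,5E,8S,10R)-1,4-epoxy-10,13-dihydroxy-8-{[(2S)-2-methyloxiran-2-yl]carbonyloxy}germacra-5,7(11)-dien-6,12-olide | OCC1=C2/C(=C\[C@@]3(C)CC[C@H](O3)[C@](C)(O)C[C@@H]2OC(=O)[C@]2(C)CO2)OC1=O
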